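**Strategy**

The route rests on building ring A de novo by a Danheiser benzannulation. All six carbons of ring A are substituted (oxygen on C5, C7 and C8a, methyl on C6, the bridge on C8, the C4 carbonyl on C4a), so forming this ring from an ynol ether and a cyclobutenone assigns every substituent its place and avoids the 6-/8-methyl regioisomers of phloroglucinol chemistry. One thermal operation forms C8–C8a and C6–C7, closes ring A and leaves a free C8a hydroxyl next to unsubstituted C4a. The alkyne partner is a triisopropylsilyl ynol ether (benzyl ynol ethers rearrange on mild heating) that already carries the bridge stereocentre and ring T as its methyl/benzyl bis-enol ether.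

Key step: step 11

Numbering: flavanone positions are O1, C2 … C8a; ring T carbons are T1 (C–OCH3), T2 (C–CH3), T3 (C=O), T4 (bonded to the bridge), T5 (enol carbon), T6 (C(CH3)2). Enolisable ring T compounds are drawn as one tautomer.

Assumption: O-benzylation of the ring T enol (step 7) is taken to occur at the T5 oxygen, giving the cross-conjugated 2,5-dienone; the T3–O regioisomer, if formed, would converge on the same target at the final hydrogenolysis.

**Route**

Step 1
Reactants: 1 2,4,6-trihydroxybenzoic acid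
Product: 2 benzyl 2,4,6-trihydroxybenzoate
Conditions: BnBr (1.05 equiv), NaHCO3 (1.1 equiv), DMF, rt
Reagents that add atoms: benzyl bromide BrCc1ccccc1
Why: Chemoselective SN2 O-alkylation of the carboxylate, the only group ionised by hydrogencarbonate, installs a blocking group on the future T4 carbon that can later be removed by hydrogenolysis without acid or base.

Step 2
Reactants: 2 benzyl 2,4,6-trihydroxybenzoate
Product: 3 benzyl 2,6-dihydroxy-4-methoxybenzoate
Conditions: Me2SO4 (1.0 equiv), K2CO3 (1.1 equiv), acetone, rt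
Reagents that add atoms: dimethyl sulfate COS(=O)(=O)OC
Why: Williamson etherification is expected at the 4-hydroxyl, the only one not held in a hydrogen bond to the ester carbonyl, and this oxygen becomes the T1 methyl enol ether so that its position is fixed from the start.

Step 3
Reactants: 3 benzyl 2,6-dihydroxy-4-methoxybenzoate
Product: 4 benzyl 2-hydroxy-4-methoxy-3,3,5-trimethyl-6-oxocyclohexa-1,4-diene-1-carboxylate
Conditions: MeI (3.3 equiv), NaOMe (4 equiv), MeOH, 0 °C to rt
Reagents that add atoms: iodomethane CI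
Why: Dearomatising C-methylation of the phloroglucinolate (the classical entry to syncarpic-acid-type triketones) should methylate C3 and C5 and then once more at either of these equivalent carbons, the O-methyl group forcing the enol ether to lie between the gem-dimethyl and C-methyl carbons, while the ester-bearing carbon and the ester (a vinylogous carbonate in the anions) should stay untouched.

Step 4
Reactants: 4 benzyl 2-hydroxy-4-methoxy-3,3,5-trimethyl-6-oxocyclohexa-1,4-diene-1-carboxylate
Product: 6 5-hydroxy-3-methoxy-2,4,4-trimethylcyclohexa-2,5-dien-1-one, via carboxylic acid 5 (not isolated)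
Conditions: H2 (1 atm), 10% Pd/C, EtOAc, rt; then 40 °C
Reagents that add atoms: none
Why: Hydrogenolysis of the benzyl ester gives a beta-keto acid that should lose CO2 spontaneously (decarboxylation), freeing T4 under neutral conditions that spare the acid-labile methyl enol ether.

Step 5
Reactants: 6 5-hydroxy-3-methoxy-2,4,4-trimethylcyclohexa-2,5-dien-1-one; 7 isobutyraldehyde
Product: 8 5-methoxy-4,6,6-trimethyl-2-(2-methylpropylidene)cyclohex-4-ene-1,3-dione (E/Z mixture)
Conditions: 7 (5 equiv), piperidine (10 mol%), AcOH (10 mol%), 4 Å molecular sieves, CH2Cl2, 0 °C to rt; used crude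
Reagents that add atoms: none
Why: Knoevenagel condensation of the cyclic 1,3-dione with an excess of the branched aldehyde should stop at the alkylidene stage, as it does for isobutylidene derivatives of related triketones.

Step 6
Reactants: 8 5-methoxy-4,6,6-trimethyl-2-(2-methylpropylidene)cyclohex-4-ene-1,3-dione; 9 ethynyltrimethylsilane
Product: 10 5-hydroxy-3-methoxy-2,4,4-trimethyl-6-[(3S)-4-methyl-1-(trimethylsilyl)pent-1-yn-3-yl]cyclohexa-2,5-dien-1-one
Conditions: [Rh(OAc)(C2H4)2]2 (2.5 mol%), DTBM-SEGPHOS (5.5 mol%), 9 (3 equiv), 1,4-dioxane, 50 °C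
Reagents that add atoms: none
Why: Asymmetric conjugate alkynylation by an alkynyl complex of monovalent rhodium (known for enones and for alkylidene 1,3-dicarbonyl acceptors with silylacetylenes) creates the bridge stereocentre under ligand control; both alkene geometries should converge because exchanging the flanking carbonyls also exchanges the exposed face, and the ligand antipode is chosen to give the S adduct.

Step 7
Reactants: 10 5-hydroxy-3-methoxy-2,4,4-trimethyl-6-[(3S)-4-methyl-1-(trimethylsilyl)pent-1-yn-3-yl]cyclohexa-2,5-dien-1-one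
Product: 12 5-(benzyloxy)-3-methoxy-2,4,4-trimethyl-6-[(3R)-4-methylpent-1-yn-3-yl]cyclohexa-2,5-dien-1-one, via silylalkyne benzyl ether 11 (not isolated)
Conditions: BnBr (1.2 equiv), K2CO3 (2.5 equiv), DMF, rt; then MeOH, rt
Reagents that add atoms: benzyl bromide BrCc1ccccc1
Why: O-alkylation of the acidic enol (C-alkylation at the congested T4 being disfavoured) gives the doubly vinylogous ester, and carbonate in methanol then removes the C-silyl group by standard protodesilylation (the descriptor changes from S to R only because silicon no longer ranks the alkyne first).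

Step 8
Reactants: 12 5-(benzyloxy)-3-methoxy-2,4,4-trimethyl-6-[(3R)-4-methylpent-1-yn-3-yl]cyclohexa-2,5-dien-1-one
Product: 14 5-(benzyloxy)-3-methoxy-2,4,4-trimethyl-6-[(3R)-4-methyl-1-{[tri(propan-2-yl)silyl]oxy}pent-1-yn-3-yl]cyclohexa-2,5-dien-1-one, via lithium ynolate 13 (not isolated)
Conditions: LiHMDS (2.2 equiv), THF, −78 °C; t-BuOOH (1.1 equiv, in decane), −78 to 0 °C; TIPSOTf (1.3 equiv), −78 to 0 °C; Et3N-deactivated silica
Reagents that add atoms: tert-butyl hydroperoxide CC(C)(C)OO; triisopropylsilyl trifluoromethanesulfonate CC(C)[Si](C(C)C)(C(C)C)OS(=O)(=O)C(F)(F)F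
Why: Oxygen transfer from lithium tert-butyl peroxide to the lithium acetylide (the established ynolate route to siloxyalkynes) followed by O-silylation should give the silyl ynol ether without touching the bridge centre, whose C–H is far less acidic than the acetylenic C–H.

Step 9
Reactants: 15 1-ethoxyprop-1-yne; 16 acetone
Product: 18 3-ethoxy-2-methylcyclobut-2-en-1-one, via ketene 17 (not isolated)
Conditions: 16 pyrolysed over a glowing filament (ketene lamp); ketene stream passed into 15, CH2Cl2, 0 °C to rt
Reagents that add atoms: none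
Why: Ketene adds [2+2] to the electron-rich ynol ether with its carbonyl carbon on the methyl-bearing alkyne carbon, the classical cycloaddition route to 3-alkoxycyclobutenones.

Step 10
Reactants: 18 3-ethoxy-2-methylcyclobut-2-en-1-one; 19 benzyl alcohol
Product: 20 3-(benzyloxy)-2-methylcyclobut-2-en-1-one
Conditions: 19 (3 equiv), camphorsulfonic acid (5 mol%), toluene, 40 °C, reduced pressure (EtOH removed)
Reagents that add atoms: none
Why: Acid-catalysed vinylogous transesterification (addition–elimination at C3), driven by removal of ethanol, exchanges the ethyl group for a benzyl group that hydrogenolysis can remove at the end.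

Step 11
Reactants: 14 5-(benzyloxy)-3-methoxy-2,4,4-trimethyl-6-[(3R)-4-methyl-1-{[tri(propan-2-yl)silyl]oxy}pent-1-yn-3-yl]cyclohexa-2,5-dien-1-one; 20 3-(benzyloxy)-2-methylcyclobut-2-en-1-one
Product: 25 5-(benzyloxy)-6-[(1R)-1-{4-(benzyloxy)-6-hydroxy-3-methyl-2-[(triisopropylsilyl)oxy]phenyl}-2-methylpropyl]-3-methoxy-2,4,4-trimethylcyclohexa-2,5-dien-1-one, via vinylketene 21 (not isolated), via vinylcyclobutenone 22 (not isolated), via dienylketene 23 (not isolated), via cyclohexadienone 24 (not isolated)
Conditions: 20 (1.5 equiv), degassed toluene (0.4 M), sealed tube, base-washed glass, 85 °C; then 110 °C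
Reagents that add atoms: none
Why: Heating opens 20 by 4π electrocyclic ring opening to vinylketene 21, whose ketene C=C adds [2+2] to the siloxyalkyne to give 22; a second 4π opening gives dienylketene 23, 6π electrocyclisation gives dienone 24 and tautomerisation gives phenol 25. The closest known reaction is the Danheiser benzannulation of cyclobutenones with siloxyalkynes, which gives resorcinol monosilyl ethers. Ring A is closed by thermal disrotatory 6π electrocyclisation between the ketene carbon (C8a) and the terminal methylene (C4a), after the [2+2] step has made the C8–C8a and C6–C7 bonds. No stereocentre is created, and the bridge centre is a spectator with no acidic hydrogen under these neutral conditions. The step needs complete regioselectivity in the [2+2] addition, which the polarised ynol ether secures because its nucleophilic, bridge-bearing carbon attacks the ketene carbonyl carbon; the C8a hydroxyl thus derives from the ketene oxygen, C8 and C7 from the two alkyne carbons, and C6, C5 and C4a from C2, C3 and C4 of the four-membered ring. Ring T is carried as a bis-enol ether without any O–H so that it cannot add to the ketene, and the silyl ynol ether should survive the temperature that the ring opening needs.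

Step 12
Reactants: 25 ring A phenol (C8a–OH free, C7–OTIPS, C5–OBn, C4a–H)
Product: 26 C4a-iodo derivative of 25
Conditions: N-iodosuccinimide (1.05 equiv), CH2Cl2, −20 to 0 °C, dark
Reagents that add atoms: N-iodosuccinimide O=C1CCC(=O)N1I
Why: Electrophilic aromatic iodination can only occur at C4a, the single unsubstituted and triply oxygen-activated position, under neutral conditions that avoid acid-induced cyclisation of the C8a phenol onto ring T.

Step 13
Reactants: 26 C4a-iodo phenol; 27 tributyl(1-ethoxyethenyl)stannane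
Product: 29 C4a-acetyl phenol (2-hydroxyacetophenone of ring A), via aryl enol ether 28 (not isolated)
Conditions: 27 (1.5 equiv), Pd2(dba)3 (2.5 mol%), AsPh3 (20 mol%), CuI (10 mol%), DMF, 60 °C; then 0.5 M HCl, THF, 0 °C
Reagents that add atoms: water O
Why: Stille coupling (zerovalent palladium) with the acyl-anion equivalent followed by mild hydrolysis of the enol ether installs the acetyl group regiospecifically at C4a without a Lewis acid.

Step 14
Reactants: 29 C4a-acetyl phenol; 30 N,N-dimethylformamide dimethyl acetal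
Product: 32 5-(benzyloxy)-8-[(1R)-1-(2-(benzyloxy)-4-methoxy-3,3,5-trimethyl-6-oxocyclohexa-1,4-dien-1-yl)-2-methylpropyl]-6-methyl-7-[(triisopropylsilyl)oxy]-4H-chromen-4-one, via enaminone 31 (not isolated)
Conditions: 30 (3 equiv), toluene, 90 °C; concentrate; AcOH, 50 °C
Reagents that add atoms: none
Why: Condensation of the methyl ketone with the amide acetal gives an enaminone that cyclises by 6-endo oxa-Michael addition of the C8a hydroxyl with loss of dimethylamine, the standard enaminone route to chromones.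

Step 15
Reactants: 32 chromone; 33 phenylboronic acid
Product: 34 (2S)-5-(benzyloxy)-8-[(1R)-1-(2-(benzyloxy)-4-methoxy-3,3,5-trimethyl-6-oxocyclohexa-1,4-dien-1-yl)-2-methylpropyl]-6-methyl-2-phenyl-7-[(triisopropylsilyl)oxy]-2,3-dihydro-4H-chromen-4-one
Conditions: 33 (2 equiv), Pd(OCOCF3)2 (5 mol%), (R)-t-BuPyOx (6 mol%), NH4PF6 (30 mol%), H2O (5 equiv), ClCH2CH2Cl, 60 °C
Reagents that add atoms: none
Why: Asymmetric conjugate addition of the arylboronic acid catalysed by cationic divalent palladium with a pyridine–oxazoline ligand (established for chromones) sets C2 under catalyst control, independent of the remote bridge centre; the R ligand is expected to give 2S, and its antipode would be used if the sense proved opposite.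

Step 16
Reactants: 34 protected flavanone
Product: 36 (2S)-5,7-dihydroxy-8-[(1R)-1-(2-hydroxy-4-methoxy-3,3,5-trimethyl-6-oxocyclohexa-1,4-dien-1-yl)-2-methylpropyl]-6-methyl-2-phenyl-2,3-dihydro-4H-chromen-4-one, via desilylated flavanone 35 (not isolated)
Conditions: TBAF (1.5 equiv), AcOH (1.5 equiv), THF, 0 °C to rt; then EtOAc, 10% Pd/C, H2 (1 atm), rt
Reagents that add atoms: none
Why: Acetic-acid-buffered fluoride desilylation cleaves the aryl silyl ether without base-induced retro-oxa-Michael racemisation at C2, and hydrogenolysis then removes the aryl and vinylogous-ester benzyl groups under neutral conditions that should leave the flavanone and the methyl enol ether intact.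

**Compound list**

1 | 2,4,6-trihydroxybenzoic acid | OC(=O)c1c(O)cc(O)cc1O | starting material
2 | benzyl 2,4,6-trihydroxybenzoate | O=C(OCc1ccccc1)c1c(O)cc(O)cc1O | intermediate
3 | benzyl 2,6-dihydroxy-4-methoxybenzoate | COc1cc(O)c(C(=O)OCc2ccccc2)c(O)c1 | intermediate
4 | benzyl 2-hydroxy-4-methoxy-3,3,5-trimethyl-6-oxocyclohexa-1,4-diene-1-carboxylate | COC1=C(C)C(=O)C(C(=O)OCc2ccccc2)=C(O)C1(C)C | intermediate
5 | 2-hydroxy-4-methoxy-3,3,5-trimethyl-6-oxocyclohexa-1,4-diene-1-carboxylic acid | COC1=C(C)C(=O)C(C(=O)O)=C(O)C1(C)C | intermediate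
6 | 5-hydroxy-3-methoxy-2,4,4-trimethylcyclohexa-2,5-dien-1-one (ring T with T4–H) | COC1=C(C)C(=O)C=C(O)C1(C)C | intermediate
7 | isobutyraldehyde | CC(C)C=O | starting material
8 | 5-methoxy-4,6,6-trimethyl-2-(2-methylpropylidene)cyclohex-4-ene-1,3-dione (E/Z mixture) | COC1=C(C)C(=O)C(=CC(C)C)C(=O)C1(C)C | intermediate
9 | ethynyltrimethylsilane | C#C[Si](C)(C)C | starting material
10 | 5-hydroxy-3-methoxy-2,4,4-trimethyl-6-[(3S)-4-methyl-1-(trimethylsilyl)pent-1-yn-3-yl]cyclohexa-2,5-dien-1-one | COC1=C(C)C(=O)C([C@@H](C#C[Si](C)(C)C)C(C)C)=C(O)C1(C)C | intermediate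
11 | 5-(benzyloxy)-3-methoxy-2,4,4-trimethyl-6-[(3S)-4-methyl-1-(trimethylsilyl)pent-1-yn-3-yl]cyclohexa-2,5-dien-1-one | COC1=C(C)C(=O)C([C@@H](C#C[Si](C)(C)C)C(C)C)=C(OCc2ccccc2)C1(C)C | intermediate
12 | 5-(benzyloxy)-3-methoxy-2,4,4-trimethyl-6-[(3R)-4-methylpent-1-yn-3-yl]cyclohexa-2,5-dien-1-one | COC1=C(C)C(=O)C([C@@H](C#C)C(C)C)=C(OCc2ccccc2)C1(C)C | intermediate
13 | lithium (3R)-3-[2-(benzyloxy)-4-methoxy-3,3,5-trimethyl-6-oxocyclohexa-1,4-dien-1-yl]-4-methylpent-1-yn-1-olate | COC1=C(C)C(=O)C([C@@H](C#C[O-])C(C)C)=C(OCc2ccccc2)C1(C)C.[Li+] | intermediate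
14 | 5-(benzyloxy)-3-methoxy-2,4,4-trimethyl-6-[(3R)-4-methyl-1-{[tri(propan-2-yl)silyl]oxy}pent-1-yn-3-yl]cyclohexa-2,5-dien-1-one | COC1=C(C)C(=O)C([C@@H](C#CO[Si](C(C)C)(C(C)C)C(C)C)C(C)C)=C(OCc2ccccc2)C1(C)C | intermediate
15 | 1-ethoxyprop-1-yne | CCOC#CC | starting material
16 | acetone | CC(C)=O | starting material
17 | ketene (ethenone) | C=C=O | intermediate
18 | 3-ethoxy-2-methylcyclobut-2-en-1-one | CCOC1=C(C)C(=O)C1 | intermediate
19 | benzyl alcohol | OCc1ccccc1 | starting material
20 | 3-(benzyloxy)-2-methylcyclobut-2-en-1-one | CC1=C(OCc2ccccc2)CC1=O | intermediate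
21 | 3-(benzyloxy)-2-methylbuta-1,3-dien-1-one (vinylketene) | C=C(OCc1ccccc1)C(C)=C=O | intermediate
22 | 4-[1-(benzyloxy)ethenyl]-4-methyl-3-[(triisopropylsilyl)oxy]cyclobut-2-en-1-one bearing at C2 the (ring T)(isopropyl)methyl group of 14, bridge configured as in 14, both C4 epimers | COC1=C(C)C(=O)C([C@@H](C2=C(O[Si](C(C)C)(C(C)C)C(C)C)C(C)(C(=C)OCc3ccccc3)C2=O)C(C)C)=C(OCc2ccccc2)C1(C)C | intermediate
23 | 5-(benzyloxy)-4-methyl-3-[(triisopropylsilyl)oxy]hexa-1,3,5-trien-1-one bearing at C2 the bridge group of 14 (dienylketene, bridge configured as in 14) | COC1=C(C)C(=O)C([C@@H](C(=C=O)C(O[Si](C(C)C)(C(C)C)C(C)C)=C(C)C(=C)OCc2ccccc2)C(C)C)=C(OCc2ccccc2)C1(C)C | intermediate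
24 | cyclohexa-2,4-dien-1-one tautomer of 25 (C8a carbonyl, C4a methylene, bridge configured as in 14) | COC1=C(C)C(=O)C([C@@H](C2=C(O[Si](C(C)C)(C(C)C)C(C)C)C(C)=C(OCc3ccccc3)CC2=O)C(C)C)=C(OCc2ccccc2)C1(C)C | intermediate
25 | 5-(benzyloxy)-6-[(1R)-1-{4-(benzyloxy)-6-hydroxy-3-methyl-2-[(triisopropylsilyl)oxy]phenyl}-2-methylpropyl]-3-methoxy-2,4,4-trimethylcyclohexa-2,5-dien-1-one | COC1=C(C)C(=O)C([C@@H](c2c(O[Si](C(C)C)(C(C)C)C(C)C)c(C)c(OCc3ccccc3)cc2O)C(C)C)=C(OCc2ccccc2)C1(C)C | intermediate
26 | 5-(benzyloxy)-6-[(1R)-1-{4-(benzyloxy)-6-hydroxy-5-iodo-3-methyl-2-[(triisopropylsilyl)oxy]phenyl}-2-methylpropyl]-3-methoxy-2,4,4-trimethylcyclohexa-2,5-dien-1-one | COC1=C(C)C(=O)C([C@@H](c2c(O[Si](C(C)C)(C(C)C)C(C)C)c(C)c(OCc3ccccc3)c(I)c2O)C(C)C)=C(OCc2ccccc2)C1(C)C | intermediate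
27 | tributyl(1-ethoxyethenyl)stannane | CCCC[Sn](CCCC)(CCCC)C(=C)OCC | starting material
28 | 5-(benzyloxy)-6-[(1R)-1-{4-(benzyloxy)-5-(1-ethoxyethenyl)-6-hydroxy-3-methyl-2-[(triisopropylsilyl)oxy]phenyl}-2-methylpropyl]-3-methoxy-2,4,4-trimethylcyclohexa-2,5-dien-1-one | COC1=C(C)C(=O)C([C@@H](c2c(O[Si](C(C)C)(C(C)C)C(C)C)c(C)c(OCc3ccccc3)c(C(=C)OCC)c2O)C(C)C)=C(OCc2ccccc2)C1(C)C | intermediate
29 | 6-[(1R)-1-{5-acetyl-4-(benzyloxy)-6-hydroxy-3-methyl-2-[(triisopropylsilyl)oxy]phenyl}-2-methylpropyl]-5-(benzyloxy)-3-methoxy-2,4,4-trimethylcyclohexa-2,5-dien-1-one | COC1=C(C)C(=O)C([C@@H](c2c(O[Si](C(C)C)(C(C)C)C(C)C)c(C)c(OCc3ccccc3)c(C(C)=O)c2O)C(C)C)=C(OCc2ccccc2)C1(C)C | intermediate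
30 | N,N-dimethylformamide dimethyl acetal | COC(OC)N(C)C | starting material
31 | 5-(benzyloxy)-6-[(1R)-1-{4-(benzyloxy)-5-[(2E)-3-(dimethylamino)prop-2-enoyl]-6-hydroxy-3-methyl-2-[(triisopropylsilyl)oxy]phenyl}-2-methylpropyl]-3-methoxy-2,4,4-trimethylcyclohexa-2,5-dien-1-one | COC1=C(C)C(=O)C([C@@H](c2c(O[Si](C(C)C)(C(C)C)C(C)C)c(C)c(OCc3ccccc3)c(C(=O)/C=C/N(C)C)c2O)C(C)C)=C(OCc2ccccc2)C1(C)C | intermediate
32 | 5-(benzyloxy)-8-[(1R)-1-(2-(benzyloxy)-4-methoxy-3,3,5-trimethyl-6-oxocyclohexa-1,4-dien-1-yl)-2-methylpropyl]-6-methyl-7-[(triisopropylsilyl)oxy]-4H-chromen-4-one | COC1=C(C)C(=O)C([C@@H](c2c(O[Si](C(C)C)(C(C)C)C(C)C)c(C)c(OCc3ccccc3)c3c2OC=CC3=O)C(C)C)=C(OCc2ccccc2)C1(C)C | intermediate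
33 | phenylboronic acid | OB(O)c1ccccc1 | starting material
34 | (2S)-5-(benzyloxy)-8-[(1R)-1-(2-(benzyloxy)-4-methoxy-3,3,5-trimethyl-6-oxocyclohexa-1,4-dien-1-yl)-2-methylpropyl]-6-methyl-2-phenyl-7-[(triisopropylsilyl)oxy]-2,3-dihydro-4H-chromen-4-one | COC1=C(C)C(=O)C([C@@H](c2c(O[Si](C(C)C)(C(C)C)C(C)C)c(C)c(OCc3ccccc3)c3c2O[C@H](c2ccccc2)CC3=O)C(C)C)=C(OCc2ccccc2)C1(C)C | intermediate
35 | (2S)-5-(benzyloxy)-8-[(1R)-1-(2-(benzyloxy)-4-methoxy-3,3,5-trimethyl-6-oxocyclohexa-1,4-dien-1-yl)-2-methylpropyl]-7-hydroxy-6-methyl-2-phenyl-2,3-dihydro-4H-chromen-4-one | COC1=C(C)C(=O)C([C@@H](c2c(O)c(C)c(OCc3ccccc3)c3c2O[C@H](c2ccccc2)CC3=O)C(C)C)=C(OCc2ccccc2)C1(C)C | intermediate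
36 | (2S)-5,7-dihydroxy-8-[(1R)-1-(2-hydroxy-4-methoxy-3,3,5-trimethyl-6-oxocyclohexa-1,4-dien-1-yl)-2-methylpropyl]-6-methyl-2-phenyl-2,3-dihydro-4H-chromen-4-one | COC1=C(C)C(=O)C([C@@H](c2c(O)c(C)c(O)c3c2O[C@H](c2ccccc2)CC3=O)C(C)C)=C(O)C1(C)C | target

**Step count**

Total: 16 steps. Longest linear sequence: 14 steps (steps 1–8, then 11–16); the cyclobutenone branch (steps 9–10) is convergent.

**Steps most likely to fail**

1. Step 11 (benzannulation). The vinylogous-ester cyclobutenone may resist 4π ring opening below the temperature at which the siloxyalkyne degrades. The [2+2] addition may also stall at the branched, hindered alkyne carbon so that the ketene dimerises, the ring T carbonyl oxygen may intercept the ketene or the dipolar cycloaddition intermediate, and the new C8a phenol may cyclise onto ring T at high temperature. Fallback: setting out from siloxyalkyne 14, vinylketene 21 would be generated at 25–40 °C by triethylamine-induced 1,4-dehydrochlorination of 3-(benzyloxy)-2-methylbut-2-enoyl chloride F3. F3 would be made from commercial ethyl 2-methylacetoacetate by acid-catalysed enol etherification with benzyl alcohol to ethyl 3-(benzyloxy)-2-methylbut-2-enoate F1, saponification to 3-(benzyloxy)-2-methylbut-2-enoic acid F2 and treatment with oxalyl chloride. The ketene would be trapped in situ by 14 to give cyclobutenone adduct 22, which on warming to about 80 °C passes through 23 and 24 and rejoins the route at phenol 25. This ketene–siloxyalkyne annulation from unsaturated acid chlorides is known for resorcinol synthesis and removes the need to open a cyclobutenone.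

2. Step 6 (asymmetric alkynylation). Enantioface discrimination may be poor on the unsymmetrical, chelating acceptor. The diketonate product may sequester rhodium, the alkylidene may isomerise to its dienol, and the alkyne may dimerise. Fallback: setting out from alkylidene 8, copper-catalysed conjugate addition of commercial ethynylmagnesium bromide (CuI, THF, −40 °C) would give the racemic adduct 5-hydroxy-3-methoxy-2,4,4-trimethyl-6-(4-methylpent-1-yn-3-yl)cyclohexa-2,5-dien-1-one F4. This acidic enol would be resolved by crystallising its salt with 1-phenylethylamine, the 1-phenylethylammonium salt of the R enol F5 (whichever amine enantiomer makes this the less soluble diastereomeric salt would be used). Cold dilute citric acid would liberate 5-hydroxy-3-methoxy-2,4,4-trimethyl-6-[(3R)-4-methylpent-1-yn-3-yl]cyclohexa-2,5-dien-1-one F6, and O-benzylation as in step 7 (BnBr, K2CO3, DMF) rejoins the route at 12.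

3. Step 15 (conjugate arylation). Carbopalladation of the electron-rich, hindered chromone may be slow, so that protodeboronation and biaryl formation consume the boronic acid, and C2 selectivity may erode. Fallback: setting out from acetophenone 29, pyrrolidine-mediated condensation with benzaldehyde (EtOH, 60 °C) would give the 2'-hydroxychalcone of ring A F7. Under the same conditions F7 cyclises by reversible oxa-Michael addition to a mixture of 34 and the 2R epimer of 34 F8. Because the bridge centre is fixed these are diastereomers, separable by chromatography, and F8 would be returned to the equilibration, so the route is rejoined at 34.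

**Further compounds**

F1 | step 11 | ethyl 3-(benzyloxy)-2-methylbut-2-enoate | CCOC(=O)C(C)=C(C)OCc1ccccc1
F2 | step 11 | 3-(benzyloxy)-2-methylbut-2-enoic acid | OC(=O)C(C)=C(C)OCc1ccccc1
F3 | step 11 | 3-(benzyloxy)-2-methylbut-2-enoyl chloride | ClC(=O)C(C)=C(C)OCc1ccccc1
F4 | step 6 | racemic 5-hydroxy-3-methoxy-2,4,4-trimethyl-6-(4-methylpent-1-yn-3-yl)cyclohexa-2,5-dien-1-one | COC1=C(C)C(=O)C(C(C#C)C(C)C)=C(O)C1(C)C
F5 | step 6 | 1-phenylethylammonium salt of the R enol (hand of the amine not drawn) | COC1=C(C)C(=O)C([C@@H](C#C)C(C)C)=C([O-])C1(C)C.CC([NH3+])c1ccccc1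
F6 | step 6 | 5-hydroxy-3-methoxy-2,4,4-trimethyl-6-[(3R)-4-methylpent-1-yn-3-yl]cyclohexa-2,5-dien-1-one | COC1=C(C)C(=O)C([C@@H](C#C)C(C)C)=C(O)C1(C)C
F7 | step 15 | 2'-hydroxychalcone of ring A (C4a cinnamoyl analogue of 29) | COC1=C(C)C(=O)C([C@@H](c2c(O[Si](C(C)C)(C(C)C)C(C)C)c(C)c(OCc3ccccc3)c(C(=O)/C=C/c3ccccc3)c2O)C(C)C)=C(OCc2ccccc2)C1(C)C
F8 | step 15 | 2R epimer of 34 | COC1=C(C)C(=O)C([C@@H](c2c(O[Si](C(C)C)(C(C)C)C(C)C)c(C)c(OCc3ccccc3)c3c2O[C@@H](c2ccccc2)CC3=O)C(C)C)=C(OCc2ccccc2)C1(C)C
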